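**Strategy.** The quinone ring is assembled, not functionalized. Numbering the ring C1(=O), C2(CH3), C3(CH3), C4(=O), C5(side chain), C6(CH3), the C1–C4 half is a symmetric 2,3-dimethylmaleoyl unit and C5=C6 is an internal alkyne. A maleoylcobalt complex, obtained by insertion of cobalt into the C(O)–C(O) bond of 3,4-dimethylcyclobutenedione, takes up the alkyne and forms C4–C5 and C1–C6 in one operation, delivering the ring directly at the quinone oxidation level; the symmetry of the maleoyl half removes any regiochemical issue. The alkyne already carries the whole side chain, whose tertiary carbinol comes from Sharpless epoxidation of natural phytol.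

Key step: step 7

Remark on the chemistry: natural phytol is taken as the single (2E,7R,11R) isomer (chlorophyll-derived material); its two methyl-bearing stereocentres are carried through unchanged and become the two remote R centres of the target.

**Step 1**
Reactants: 1 natural phytol, (2E,7R,11R)-3,7,11,15-tetramethylhexadec-2-en-1-ol
Product: 2 (2R,3R)-2,3-epoxyphytol, [(2R,3R)-3-methyl-3-[(4R,8R)-4,8,12-trimethyltridecyl]oxiran-2-yl]methanol
Conditions: Ti(OiPr)4 (cat.), D-(−)-diethyl tartrate (cat.), t-BuOOH, 4 Å molecular sieves, CH2Cl2, −20 °C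
Reagents that add atoms: tert-butyl hydroperoxide, CC(C)(C)OO
Why: Katsuki–Sharpless asymmetric epoxidation of an (E)-trisubstituted allylic alcohol under reagent control; the D-(−)-tartrate complex should deliver oxygen to the face that gives the (2R,3R) oxirane (the mirror sense of the (2S,3S) outcome of geraniol with the L-(+)-ester), which fixes the future carbinol carbon C3 as R.

**Step 2**
Reactants: 2 (2R,3R)-2,3-epoxyphytol
Product: 3 (3R,7R,11R)-3,7,11,15-tetramethylhexadecane-1,3-diol
Conditions: NaAlH2(OCH2CH2OCH3)2, THF, 0 °C to rt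
Reagents that add atoms: none
Why: Reductive opening of a 2,3-epoxy alcohol by an alkoxyaluminium hydride, in which the aluminate bound at O1 delivers hydride to C2, the only non-quaternary oxirane carbon, so the C3–O bond is untouched and the tertiary carbinol keeps its R configuration.

**Step 3**
Reactants: 3 (3R,7R,11R)-3,7,11,15-tetramethylhexadecane-1,3-diol
Product: 4 (3R,7R,11R)-3-hydroxy-3,7,11,15-tetramethylhexadecyl 4-methylbenzenesulfonate
Conditions: TsCl, pyridine, CH2Cl2, 0 °C
Reagents that add atoms: p-toluenesulfonyl chloride, Cc1ccc(cc1)S(=O)(=O)Cl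
Why: Selective sulfonylation (tosylation) of the unhindered primary hydroxyl; the tertiary hydroxyl is too hindered to react under these conditions.

**Step 4**
Reactants: 4 (3R,7R,11R)-3-hydroxy-3,7,11,15-tetramethylhexadecyl 4-methylbenzenesulfonate
Product: 5 (6R,10R,14R)-6,10,14,18-tetramethylnonadec-2-yn-6-ol
Conditions: LiC≡CCH3 (3 equiv), THF/DMPU, −20 °C to rt
Reagents that add atoms: 1-propynyllithium, CC#C[Li]
Why: SN2 alkylation of a lithium acetylide by the primary tosylate in a dipolar aprotic co-solvent; one equivalent of acetylide is spent on the tertiary hydroxyl, whose hindered lithium alkoxide should close the strained four-membered ring more slowly than the external acetylide attacks, and the carbinol carbon is not touched.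

**Step 5**
Reactants: 6 diisopropyl squarate, 3,4-diisopropoxycyclobut-3-ene-1,2-dione
Product: 8 3,4-dimethylcyclobut-3-ene-1,2-dione, via bis-adduct diol 7 (not isolated)
Conditions: MeLi (2.4 equiv), THF, −78 to 0 °C; then 12 M HCl, CH2Cl2, rt
Reagents that add atoms: methyllithium, C[Li]; water, O
Why: Double 1,2-addition of methyllithium to the two squarate carbonyls, then acid-catalysed ionization of each tertiary carbinol through the vinylogous isopropoxy group and hydrolysis (squarate carbonyl transposition), which moves the carbonyls onto the former alkoxy carbons and leaves the two methyl-bearing carbons as the ring alkene.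

**Step 6**
Reactants: 8 3,4-dimethylcyclobut-3-ene-1,2-dione
Product: 10 chloro(dimethylglyoxime)(2,3-dimethylmaleoyl)(pyridine)cobalt, via bis(triphenylphosphine) maleoylcobalt chloride 9 (not isolated)
Conditions: ClCo(PPh3)3, benzene, rt; then dimethylglyoxime, pyridine, rt
Reagents that add atoms: chlorotris(triphenylphosphine)cobalt, Cl[Co-3]([P+](c1ccccc1)(c1ccccc1)c1ccccc1)([P+](c1ccccc1)(c1ccccc1)c1ccccc1)[P+](c1ccccc1)(c1ccccc1)c1ccccc1; dimethylglyoxime, CC(=NO)C(C)=NO; pyridine, c1ccncc1
Why: Oxidative addition of monovalent cobalt into the strained bond between the two carbonyl carbons of the cyclobutenedione gives the trivalent cobaltacyclopentenedione (maleoylcobalt complex), and ligand exchange of both phosphines for dimethylglyoxime and pyridine gives the six-coordinate form of the maleoyl unit that should insert alkynes readily.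

**Step 7**
Reactants: 10 chloro(dimethylglyoxime)(2,3-dimethylmaleoyl)(pyridine)cobalt; 5 (6R,10R,14R)-6,10,14,18-tetramethylnonadec-2-yn-6-ol
Product: 11 tocopherylquinone, 2-[(3R,7R,11R)-3-hydroxy-3,7,11,15-tetramethylhexadecyl]-3,5,6-trimethylcyclohexa-2,5-diene-1,4-dione
Conditions: CoCl2·6H2O, ClCH2CH2Cl, 80 °C
Reagents that add atoms: none
Why: Lewis-acid-assisted loss of pyridine from the trivalent cobalt opens a coordination site for the alkyne, migratory insertion into one cobalt–acyl bond forms the first acyl–alkyne bond and a seven-membered cobaltacycle, and reductive elimination forms the second acyl–alkyne bond and releases the quinone together with monovalent cobalt. The closest known reaction type is the quinone synthesis from maleoyl- or phthaloylcobalt complexes and alkynes, a metal-templated formal [4+2] union of a 1,4-diacyl unit with an alkyne. The six-membered quinone ring is closed by C–C reductive elimination from the seven-membered metallacycle, not by an ionic or pericyclic cyclization. No stereocentre is formed, and the three existing ones are remote from the reacting atoms. The step needs only chemoselectivity: the symmetric 2,3-dimethylmaleoyl unit makes both orientations of the unsymmetrical alkyne converge on one quinone, and the mild hydrated CoCl2 promoter is chosen so that the free tertiary hydroxyl should survive.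

**Compound list**
1 | natural phytol, (2E,7R,11R)-3,7,11,15-tetramethylhexadec-2-en-1-ol | OC/C=C(\C)CCC[C@H](C)CCC[C@H](C)CCCC(C)C | starting material
2 | (2R,3R)-2,3-epoxyphytol, [(2R,3R)-3-methyl-3-[(4R,8R)-4,8,12-trimethyltridecyl]oxiran-2-yl]methanol | OC[C@@H]1[C@](C)(O1)CCC[C@H](C)CCC[C@H](C)CCCC(C)C | intermediate
3 | (3R,7R,11R)-3,7,11,15-tetramethylhexadecane-1,3-diol | OCC[C@](C)(O)CCC[C@H](C)CCC[C@H](C)CCCC(C)C | intermediate
4 | (3R,7R,11R)-3-hydroxy-3,7,11,15-tetramethylhexadecyl 4-methylbenzenesulfonate | Cc1ccc(cc1)S(=O)(=O)OCC[C@](C)(O)CCC[C@H](C)CCC[C@H](C)CCCC(C)C | intermediate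
5 | (6R,10R,14R)-6,10,14,18-tetramethylnonadec-2-yn-6-ol | CC#CCC[C@](C)(O)CCC[C@H](C)CCC[C@H](C)CCCC(C)C | intermediate
6 | diisopropyl squarate, 3,4-diisopropoxycyclobut-3-ene-1,2-dione | CC(C)OC1=C(OC(C)C)C(=O)C1=O | starting material
7 | bis-adduct diol, 3,4-diisopropoxy-1,2-dimethylcyclobut-3-ene-1,2-diol (cis/trans mixture, not isolated) | CC(C)OC1=C(OC(C)C)C(C)(O)C1(C)O | intermediate
8 | 3,4-dimethylcyclobut-3-ene-1,2-dione | CC1=C(C)C(=O)C1=O | intermediate
9 | chloro(2,3-dimethylmaleoyl)bis(triphenylphosphine)cobalt, a cobaltacyclopent-3-ene-2,5-dione of trivalent cobalt (not isolated) | CC1=C(C)C(=O)[Co-2](Cl)([P+](c2ccccc2)(c2ccccc2)c2ccccc2)([P+](c2ccccc2)(c2ccccc2)c2ccccc2)C1=O | intermediate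
10 | chloro(dimethylglyoxime)(2,3-dimethylmaleoyl)(pyridine)cobalt, the same cobaltacycle carrying Cl, N,N-bound neutral dimethylglyoxime and pyridine on trivalent cobalt | CC1=C(C)C(=O)[Co-3]2(Cl)([n+]3ccccc3)([N+](O)=C(C)C(C)=[N+]2O)C1=O | intermediate
11 | tocopherylquinone, 2-[(3R,7R,11R)-3-hydroxy-3,7,11,15-tetramethylhexadecyl]-3,5,6-trimethylcyclohexa-2,5-diene-1,4-dione | CC1=C(C)C(=O)C(CC[C@](C)(O)CCC[C@H](C)CCC[C@H](C)CCCC(C)C)=C(C)C1=O | target

**Step count and risks**
Total steps: 7. Longest linear sequence: 5 steps (steps 1, 2, 3, 4 and 7); the second branch (steps 5 and 6) joins at step 7.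

Steps most likely to fail:

1. Step 7. The alkyne insertion into the cobalt–acyl bond may be sluggish for a dialkyl alkyne that carries a free, coordinating hydroxyl, and forcing conditions could ionize or dehydrate the tertiary carbinol. The fallback takes the six-membered ring from an aromatic precursor instead of building it; it sets out from tosylate 4 and comes back at 11. Trimethylhydroquinone is O-methylated (Me2SO4, K2CO3, acetone) to 1,4-dimethoxy-2,3,5-trimethylbenzene F1, which is brominated at its only free ring position (Br2, AcOH) to 1-bromo-2,5-dimethoxy-3,4,6-trimethylbenzene F2. The Grignard reagent from F2 (Mg, THF; 3 equiv, one being consumed by the hydroxyl) is coupled with 4 under Li2CuCl4 catalysis (THF, −20 °C to rt) to give (3R,7R,11R)-1-(2,5-dimethoxy-3,4,6-trimethylphenyl)-3,7,11,15-tetramethylhexadecan-3-ol F3. Oxidative demethylation with (NH4)2Ce(NO3)6 in MeCN/H2O at 0 °C should then give 11 without touching the carbinol.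

2. Step 4. Intramolecular displacement of the tosylate by the tertiary alkoxide (four-membered ring closure), or base-induced elimination, may compete with the acetylide substitution. The fallback removes the nucleophilic oxygen by protection; it sets out from 4 and comes back at 5. Silylation (Et3SiOSO2CF3, 2,6-lutidine, CH2Cl2, −78 to 0 °C) gives (3R,7R,11R)-3,7,11,15-tetramethyl-3-(triethylsilyloxy)hexadecyl 4-methylbenzenesulfonate F4. Alkylation of LiC≡CCH3 (THF/DMPU) gives triethyl{[(6R,10R,14R)-6,10,14,18-tetramethylnonadec-2-yn-6-yl]oxy}silane F5, and desilylation (Bu4NF, THF, rt) returns 5.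

3. Step 6. The oxidative insertion may be incomplete, and the acylcobalt species may decompose oxidatively during the ligand exchange. The fallback is a chromium carbene benzannulation (Dötz reaction) that needs neither 8 nor cobalt; it sets out from alkynol 5 and comes back at 11. (E)-2-Bromobut-2-ene is lithiated (t-BuLi, Et2O, −78 °C) and added to Cr(CO)6 to give lithium pentacarbonyl[(2E)-2-methylbut-2-enoyl]chromate F6, which Me3OBF4 O-methylates to pentacarbonyl[(2E)-1-methoxy-2-methylbut-2-en-1-ylidene]chromium F7. Heating F7 with 5 (THF, 50 °C) and then exposing the mixture to air should give two regioisomeric hydroquinone monomethyl ethers: 2-[(3R,7R,11R)-3-hydroxy-3,7,11,15-tetramethylhexadecyl]-4-methoxy-3,5,6-trimethylphenol F8 and 3-[(3R,7R,11R)-3-hydroxy-3,7,11,15-tetramethylhexadecyl]-4-methoxy-2,5,6-trimethylphenol F9. Both are oxidized by (NH4)2Ce(NO3)6 (MeCN/H2O, 0 °C) to the same quinone 11.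

**Further compounds**
F1 | step 7 | 1,4-dimethoxy-2,3,5-trimethylbenzene | COc1cc(C)c(OC)c(C)c1C
F2 | step 7 | 1-bromo-2,5-dimethoxy-3,4,6-trimethylbenzene | COc1c(Br)c(C)c(OC)c(C)c1C
F3 | step 7 | (3R,7R,11R)-1-(2,5-dimethoxy-3,4,6-trimethylphenyl)-3,7,11,15-tetramethylhexadecan-3-ol | COc1c(CC[C@](C)(O)CCC[C@H](C)CCC[C@H](C)CCCC(C)C)c(C)c(OC)c(C)c1C
F4 | step 4 | (3R,7R,11R)-3,7,11,15-tetramethyl-3-(triethylsilyloxy)hexadecyl 4-methylbenzenesulfonate | Cc1ccc(cc1)S(=O)(=O)OCC[C@](C)(O[Si](CC)(CC)CC)CCC[C@H](C)CCC[C@H](C)CCCC(C)C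
F5 | step 4 | triethyl{[(6R,10R,14R)-6,10,14,18-tetramethylnonadec-2-yn-6-yl]oxy}silane | CC#CCC[C@](C)(O[Si](CC)(CC)CC)CCC[C@H](C)CCC[C@H](C)CCCC(C)C
F6 | step 6 | lithium pentacarbonyl[(2E)-2-methylbut-2-enoyl]chromate | [Li+].[O-]C(=[Cr](=C=O)(=C=O)(=C=O)(=C=O)=C=O)/C(C)=C/C
F7 | step 6 | pentacarbonyl[(2E)-1-methoxy-2-methylbut-2-en-1-ylidene]chromium | COC(=[Cr](=C=O)(=C=O)(=C=O)(=C=O)=C=O)/C(C)=C/C
F8 | step 6 | 2-[(3R,7R,11R)-3-hydroxy-3,7,11,15-tetramethylhexadecyl]-4-methoxy-3,5,6-trimethylphenol | COc1c(C)c(C)c(O)c(CC[C@](C)(O)CCC[C@H](C)CCC[C@H](C)CCCC(C)C)c1C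
F9 | step 6 | 3-[(3R,7R,11R)-3-hydroxy-3,7,11,15-tetramethylhexadecyl]-4-methoxy-2,5,6-trimethylphenol | COc1c(C)c(C)c(O)c(C)c1CC[C@](C)(O)CCC[C@H](C)CCC[C@H](C)CCCC(C)C
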